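## Analysis of the target

The target 14 is 2-[2-(4-hydroxy-3-methoxyphenyl)ethyl]-6,7-dimethoxychromone. It has a benzo ring (ring A, C4a to C8a, methoxy groups on C6 and C7) fused to a 4-pyranone (ring B: O1, C2, C3, C4, C4a, C8a). A saturated two-carbon chain joins C2 to a guaiacyl ring (ring C). There is no stereocentre and no configured double bond, so every problem is one of connectivity and chemoselectivity. The free phenol of ring C is easily oxidised and alkylated and must be kept distinct from the three methyl ethers from the start. The pyranone is a vinylogous ester: hydroxide, alkoxides and amines add to C2 and open it, and C2=C3 can be hydrogenated. The difficulty is to build ring B with an sp3 chain on C2 and an unambiguous 6,7-dioxygenation pattern, and to free the phenol at the end under conditions the pyranone survives. The strategy rests on C3, the only ring B carbon that carries nothing but hydrogen. If C3 is removed and C2 is joined to C4, ring B contracts to the furanone of a 2-substituted 5,6-dimethoxybenzofuran-3(2H)-one that already holds O1, C2 with its chain, the C4 carbonyl and ring A, so ring B can be made by inserting one carbon into the C2=C3 enol-ether bond of that five-membered ring.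

## Retrosynthetic reasoning

**14 to 12.** The last bonds made are C3–H and the phenolic O–H, both by one hydrogenolysis of the 3-bromochromone benzyl ether 12 through the debrominated benzyl ether 13. The phenol has to stay masked through an ozonolysis, two base-mediated steps and a carbene reaction. A benzyl ether is the mask that comes off under the same conditions that remove the bromine the ring expansion leaves on C3. No separate deprotection is needed, and the pyranone meets neither acid nor nucleophilic base.

**12 to 9 and 10.** Ring B is cut at C2–C3 and C3–C4. This takes out C3 with its bromine as the one-carbon unit of bromoform 10 and leaves the 3-silyloxybenzofuran 9. Cuts at O1–C2, O1–C8a or C4–C4a would need an ortho-oxygenated aryl ketone or an aryloxy acid and a cyclodehydration. Cutting out C3 keeps every carbon–oxygen bond of ring B and the ring A pattern inside a five-membered precursor, so the 5,6-dimethoxy pattern of the furanone becomes the 6,7-pattern of the chromone with no isomer question. The forward reaction must deliver the dihalocarbene from 10 to the furan C2=C3 bond in preference to both arenes, then open the cyclopropane across its internal bond with loss of the silyl group.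

**9 to 8.** The O–Si bond is cut to give the ketone 8. Its only enolisable position is C2, so enol silylation can give no regioisomer, and the enol ether formed is an aromatic furan.

**8 to 7.** The two C–H bonds across the exocyclic alkene of the enone 7 are removed. Saturating after the condensation lets the two-carbon linker be made by carbonyl chemistry. The reduction must spare the benzyl ether and the aryl ketone, so a palladium catalyst moderated by a nitrogen base is planned. A homogeneous rhodium hydrogenation would be slow on a trisubstituted conjugated alkene.

**7 to 4 and 5.** The exocyclic C=C bond is cut as an aldol condensation between C2 of the furanone 5 and the arylacetaldehyde 4. C2 of 5 is activated by the ketone and by O1, and condensation with aldehydes is the characteristic reaction of this ring. The aldehyde carbon and its α-methylene become the two-carbon linker.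

**4 to 2 to 1.** The aldehyde 4 comes from oxidative cleavage of the terminal alkene of the benzyl ether 2, with loss of one carbon. 2 is the benzyl ether of eugenol 1, which already has the guaiacyl oxygenation pattern and the chain in the right position.

## Alternatives that were turned down

**Alternative 1:** Friedel–Crafts cycloacylation, cutting C4–C4a. The acid A1, (Z)-3-(3,4-dimethoxyphenoxy)-5-[3-methoxy-4-(tosyloxy)phenyl]pent-2-enoic acid, is ionised in P2O5–CH3SO3H. The acylium ion attacks the ring A position ortho to the aryloxy oxygen and para to a methoxy group, closing ring B to give the tosyl-protected chromone A2.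
- For: the cyclisation type is classical, its regiochemistry is secure because the other ortho position is flanked by two oxygens, and no step is untested. On precedent for the ring-forming step it is stronger than the chosen route.
- Against: A1 needs a conjugate addition of a phenol to a 5-arylpent-2-ynoate that itself takes several steps, with the Z geometry to control or equilibrate. The superacid medium forces a tosylate on ring C to deactivate it. Removing that tosylate from A2 needs hydroxide or a similar nucleophile, the reagent the pyranone tolerates least. The aryl enol ether of A1 can also hydrolyse and decarboxylate in acid.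
- Comparison: it is one or two steps longer. The chosen route builds the skeleton from two cheap blocks by one condensation and ends with a neutral hydrogenolysis.

**Alternative 2:** Anodic C–O coupling of a diarylpentanedione, cutting O1–C8a. The diketone A3, 5-(4-acetoxy-3-methoxyphenyl)-1-(3,4-dimethoxyphenyl)pentane-1,3-dione, is oxidised at a graphite anode in hexafluoroisopropanol with a pyridine base. The enol oxygen is joined to the ring A carbon ortho to the acyl group and para to a methoxy group, giving the acetate A4.
- For: it is the shortest on paper, since A3 comes from one Claisen condensation and ring A needs no ortho oxygen. It follows the likely biosynthetic order. On step count and atom economy it is stronger than the chosen route.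
- Against: dehydrogenative O-arylation of a dicarbonyl enol onto an acyl-deactivated arene has no close model. A3 has three oxidisable π systems, and a diketone enol usually reacts at its central carbon (coupling, dimerisation) rather than at oxygen. The product A4 stays oxidisable at the anode.
- Comparison: both key steps are untested. The chosen one runs through polar two-electron events that each have a close analogue and allow only one regiochemical outcome, while the anodic step depends on which π system is oxidised first.

**Alternative 3:** Carbonylative alkynylation–annulation, cutting C4a–C4, C4–C3 and O1–C2. 2-Iodo-4,5-dimethoxyphenol A5, carbon monoxide A6 and 4-(4-benzyloxy-3-methoxyphenyl)but-1-yne A7 react with PdCl2(PPh3)2 in diethylamine. Zerovalent palladium formed from the divalent palladium precatalyst inserts into the C–I bond, A6 inserts, the acyl-palladium couples with A7, and amine-mediated 6-endo closure of the ynone gives A8, 2-[2-(4-benzyloxy-3-methoxyphenyl)ethyl]-6,7-dimethoxychromone, the same compound as 13.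
- For: three bonds form in one convergent operation, the reaction type is established on iodophenols, and A8 is one hydrogenolysis from the target. On reliability and convergence it is stronger than the chosen route and about equal in length.
- Against: A7 needs a multistep homologation, A6 must be handled under pressure, direct non-carbonylative coupling leads to a benzofuran, and 5-exo closure to an aurone-type isomer competes.
- Comparison: the chosen route needs no toxic gas and no alkyne synthesis, and takes the linker from an oxidative cleavage of a commodity allylbenzene. It is preferred for testing a one-carbon ring expansion that would also give C3-functionalised analogues through the bromide.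

Key step: step 6

Assumptions: 5 is taken to be a purchasable building block. 7 is written as the conjugated Z-enone; any double-bond isomer formed beside it is reduced to the same ketone 8 in step 4.

## Route

Step 1
Reactants: 1 eugenol (4-allyl-2-methoxyphenol)
Product: 2 4-allyl-1-(benzyloxy)-2-methoxybenzene
Conditions: BnBr, K2CO3, acetone, reflux
Reagents that add atoms: benzyl bromide, BrCc1ccccc1
Why: Williamson ether synthesis on the phenoxide, which is the only nucleophilic site; the benzyl ether withstands ozone at low temperature, bases and the carbene step and is cleaved in step 7.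

Step 2
Reactants: 2 4-allyl-1-(benzyloxy)-2-methoxybenzene
Product: 4 (4-benzyloxy-3-methoxyphenyl)acetaldehyde, via secondary ozonide 3 (not isolated)
Conditions: O3, CH2Cl2, −78 °C; then PPh3, −78 °C → rt
Reagents that add atoms: ozone, [O-][O+]=O
Why: Criegee ozonolysis: the terminal alkene should react far faster than the dialkoxybenzene ring at −78 °C when ozone is dosed to an indicator end point, and PPh3 reduces the 1,2,4-trioxolane 3 to 4 and formaldehyde. 4 is used crude at once because arylacetaldehydes self-condense on storage.

Step 3
Reactants: 4 (4-benzyloxy-3-methoxyphenyl)acetaldehyde; 5 5,6-dimethoxybenzofuran-3(2H)-one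
Product: 7 (Z)-2-[2-(4-benzyloxy-3-methoxyphenyl)ethylidene]-5,6-dimethoxybenzofuran-3(2H)-one, via aldol adduct 6 (not isolated)
Conditions: piperidine (cat.), AcOH (cat.), 4 Å MS, CH2Cl2, 0 °C → rt, 4 added slowly
Reagents that add atoms: none
Why: Knoevenagel-type aldol condensation: C2–H of 5 is activated by the ketone and by O1 (its enolate is an aromatic benzofuran-3-olate) and adds to the aldehyde, and 6 loses water to the conjugated enone. The Z isomer, with the chain syn to O1, is the thermodynamic one as in aurones, and the geometry is removed in step 4; slow addition keeps the concentration of 4 low to limit its self-condensation.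

Step 4
Reactants: 7 (Z)-2-[2-(4-benzyloxy-3-methoxyphenyl)ethylidene]-5,6-dimethoxybenzofuran-3(2H)-one
Product: 8 2-[2-(4-benzyloxy-3-methoxyphenyl)ethyl]-5,6-dimethoxybenzofuran-3(2H)-one (racemic)
Conditions: H2 (1 atm), Pd/C, pyridine, EtOAc, rt
Reagents that add atoms: none
Why: Heterogeneous hydrogenation of the exocyclic alkene; the nitrogen base suppresses hydrogenolysis of the phenolic benzyl ether on palladium, and the aryl ketone is not reduced at 1 atm under non-acidic conditions. The C2 stereocentre forms as a racemate and is erased by enolisation in step 5.

Step 5
Reactants: 8 2-[2-(4-benzyloxy-3-methoxyphenyl)ethyl]-5,6-dimethoxybenzofuran-3(2H)-one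
Product: 9 2-[2-(4-benzyloxy-3-methoxyphenyl)ethyl]-3-(tert-butyldimethylsilyloxy)-5,6-dimethoxybenzofuran
Conditions: KN(SiMe3)2, THF, −78 °C; then tBuMe2SiCl, −78 → 0 °C
Reagents that add atoms: tert-butyldimethylsilyl chloride, CC(C)(C)[Si](C)(C)Cl
Why: Enol silyl ether formation: deprotonation at C2, the only enolisable position, gives the potassium benzofuran-3-olate, which is silylated on oxygen to the aromatic furan. The bulky silyl group is chosen to resist tert-butoxide in step 6.

Step 6
Reactants: 9 2-[2-(4-benzyloxy-3-methoxyphenyl)ethyl]-3-(tert-butyldimethylsilyloxy)-5,6-dimethoxybenzofuran; 10 bromoform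
Product: 12 2-[2-(4-benzyloxy-3-methoxyphenyl)ethyl]-3-bromo-6,7-dimethoxychromone, via dibromocyclopropane 11 (not isolated)
Conditions: CHBr3, KOtBu, hexane–toluene, −25 °C → rt
Reagents that add atoms: none
Why: Proposed new method: α-elimination of 10 with KOtBu gives singlet dibromocarbene, which should add as an electrophile to the C2=C3 bond of 9, the only π bond with two oxygen donors, to give the cis-fused dibromocyclopropane 11, whose two ring-fusion stereocentres are set cis by the concerted suprafacial addition and are erased in the next event. Ionisation of the C–Br bond syn to the five-membered ring is concerted with disrotatory opening of the shared C–C bond, a two-electron electrocyclic process, so ring B is formed by enlargement of the furan ring and not by an exo or endo cyclisation. The cation formed is a 3-bromo-4-silyloxybenzopyrylium ion, stabilised by O1 and the silyloxy group and aromatic, so the opening should occur below room temperature without silver salts. Bromide then removes the silyl group and leaves the C4 carbonyl of 12. The closest known reaction types are the dihalocarbene ring expansion of cyclic silyl enol ethers to 2-halocycloalk-2-enones and Ciamician–Dennstedt one-carbon insertions into indoles, indenes and benzofurans; the combination on a 3-silyloxybenzofuran has not been shown. Chemoselectivity for the furan bond over ring A and ring C follows from its enol-ether character, and the bulky silyl group with a sparingly soluble base in a hydrocarbon should keep Si–O cleavage slower than deprotonation of 10. The direction of opening is fixed because only cleavage of the internal bond gives an oxygen-stabilised cation. Base is kept below the amount of 10 so that 12, an acceptor at C2, is not exposed to excess alkoxide.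

Step 7
Reactants: 12 2-[2-(4-benzyloxy-3-methoxyphenyl)ethyl]-3-bromo-6,7-dimethoxychromone
Product: 14 2-[2-(4-hydroxy-3-methoxyphenyl)ethyl]-6,7-dimethoxychromone, via debrominated benzyl ether 13 (not isolated)
Conditions: H2 (1 atm), Pd/C, NaOAc, EtOAc–MeOH, rt
Reagents that add atoms: none
Why: Heterogeneous hydrogenolysis: the vinylic C3–Br bond next to the carbonyl should be cleaved first (giving 13), then the benzylic C–O bond. NaOAc takes up HBr; an amine base is avoided because nitrogen bases retard benzyl ether hydrogenolysis on palladium, the effect used in step 4. The C2=C3 bond of a 2-alkylchromone is reduced more slowly, so the reaction is stopped when hydrogen uptake ends.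

## Compound list

1 | eugenol (4-allyl-2-methoxyphenol) | COc1cc(CC=C)ccc1O | starting material
2 | 4-allyl-1-(benzyloxy)-2-methoxybenzene | COc1cc(CC=C)ccc1OCc1ccccc1 | intermediate
3 | 3-[(4-benzyloxy-3-methoxyphenyl)methyl]-1,2,4-trioxolane (racemic, not isolated) | COc1cc(CC2OCOO2)ccc1OCc1ccccc1 | intermediate
4 | (4-benzyloxy-3-methoxyphenyl)acetaldehyde | COc1cc(CC=O)ccc1OCc1ccccc1 | intermediate
5 | 5,6-dimethoxybenzofuran-3(2H)-one | COc1cc2OCC(=O)c2cc1OC | starting material
6 | 2-[2-(4-benzyloxy-3-methoxyphenyl)-1-hydroxyethyl]-5,6-dimethoxybenzofuran-3(2H)-one (mixture of racemic diastereomers, not isolated) | COc1cc2OC(C(O)Cc3ccc(OCc4ccccc4)c(OC)c3)C(=O)c2cc1OC | intermediate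
7 | (Z)-2-[2-(4-benzyloxy-3-methoxyphenyl)ethylidene]-5,6-dimethoxybenzofuran-3(2H)-one | COc1cc2O/C(=C\Cc3ccc(OCc4ccccc4)c(OC)c3)C(=O)c2cc1OC | intermediate
8 | 2-[2-(4-benzyloxy-3-methoxyphenyl)ethyl]-5,6-dimethoxybenzofuran-3(2H)-one (racemic) | COc1cc2OC(CCc3ccc(OCc4ccccc4)c(OC)c3)C(=O)c2cc1OC | intermediate
9 | 2-[2-(4-benzyloxy-3-methoxyphenyl)ethyl]-3-(tert-butyldimethylsilyloxy)-5,6-dimethoxybenzofuran | COc1cc2oc(CCc3ccc(OCc4ccccc4)c(OC)c3)c(O[Si](C)(C)C(C)(C)C)c2cc1OC | intermediate
10 | bromoform | BrC(Br)Br | starting material
11 | 1,1-dibromo-1a-[2-(4-benzyloxy-3-methoxyphenyl)ethyl]-6b-(tert-butyldimethylsilyloxy)-4,5-dimethoxy-1a,6b-dihydro-1H-cyclopropa[b]benzofuran (racemic, cis-fused, relative configuration shown, not isolated) | COc1cc2O[C@@]3(CCc4ccc(OCc5ccccc5)c(OC)c4)C(Br)(Br)[C@@]3(O[Si](C)(C)C(C)(C)C)c2cc1OC | intermediate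
12 | 2-[2-(4-benzyloxy-3-methoxyphenyl)ethyl]-3-bromo-6,7-dimethoxychromone | COc1cc(CCc2oc3cc(OC)c(OC)cc3c(=O)c2Br)ccc1OCc1ccccc1 | intermediate
13 | 2-[2-(4-benzyloxy-3-methoxyphenyl)ethyl]-6,7-dimethoxychromone (not isolated) | COc1cc(CCc2cc(=O)c3cc(OC)c(OC)cc3o2)ccc1OCc1ccccc1 | intermediate
14 | 2-[2-(4-hydroxy-3-methoxyphenyl)ethyl]-6,7-dimethoxychromone | COc1cc(CCc2cc(=O)c3cc(OC)c(OC)cc3o2)ccc1O | target

## Step count and risk

Total step count: 7. Longest linear sequence: 7 steps, from 1 to 14; 5 and 10 are purchased and enter in steps 3 and 6.

**Step 6 (key step, new method).** The most likely failures are: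
- cleavage of the Si–O bond by tert-butoxide before the carbene is captured, after which the enolate is alkylated on carbon;
- sluggish addition to a tetrasubstituted bond that is part of an aromatic furan;
- ring-opening of the bromochromone by excess alkoxide.

Fallback by known chemistry, closing ring B by cyclodehydration: it sets out from 2. Hydroboration–oxidation (BH3·THF; then H2O2, NaOH) gives 3-(4-benzyloxy-3-methoxyphenyl)propan-1-ol F1. Oxidation with TEMPO (cat.) and PhI(OAc)2 in MeCN–H2O gives 3-(4-benzyloxy-3-methoxyphenyl)propanoic acid F2. Esterification with purchased 1-(2-hydroxy-4,5-dimethoxyphenyl)ethanone F3 (DCC, DMAP cat., CH2Cl2) gives 2-acetyl-4,5-dimethoxyphenyl 3-(4-benzyloxy-3-methoxyphenyl)propanoate F4. Baker–Venkataraman acyl shift (KOtBu, THF; AcOH quench) gives 5-(4-benzyloxy-3-methoxyphenyl)-1-(2-hydroxy-4,5-dimethoxyphenyl)pentane-1,3-dione F5. Cyclodehydration (p-TsOH cat., toluene, 80 °C) gives 13, where the detour rejoins the route, and the conditions of step 7 convert 13 into 14.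

**Step 3.** Self-condensation of the enolisable aldehyde 4 under amine catalysis can outrun the cross-condensation, and the new double bond may migrate out of conjugation. Migration is harmless, since step 4 converges; self-condensation is not. Fallback by a directed aldol: it sets out from 5 and 4. 5 is silylated (Me3SiCl, Et3N, MeCN; salt filtered off) to 5,6-dimethoxy-3-(trimethylsilyloxy)benzofuran F6. A Mukaiyama aldol addition to 4 (Sc(OTf)3 cat., CH2Cl2, −78 °C), in which the aldehyde acts only as electrophile, gives 2-[2-(4-benzyloxy-3-methoxyphenyl)-1-(trimethylsilyloxy)ethyl]-5,6-dimethoxybenzofuran-3(2H)-one F7. Catalytic p-TsOH eliminates trimethylsilanol from F7 and returns to the route at 7.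

**Step 4.** Partial hydrogenolysis of the benzyl ether or slow reduction of the aryl ketone may accompany saturation of the alkene if the catalyst is not moderated enough. Fallback by homogeneous conjugate hydrosilylation: it sets out from 7. With tBuMe2SiH and RhCl(PPh3)3 (cat.) in toluene at 60 °C, hydride is delivered to the exocyclic carbon and silicon to oxygen, giving 9 directly. This skips 8 and step 5. A monovalent rhodium catalyst in solution cannot cleave the benzyl ether. It works only on the conjugated isomer, and no compound outside the compound list is made (F0).

**Step 7.** Over-reduction of C2=C3 to the chromanone, or incomplete debenzylation once bromide has accumulated on the catalyst, may occur. Fallback without hydrogen gas: it sets out from 12. BCl3 with pentamethylbenzene in CH2Cl2 at −78 °C removes the benzyl group as a cation trapped by the arene, leaving the methyl ethers, and gives 3-bromo-2-[2-(4-hydroxy-3-methoxyphenyl)ethyl]-6,7-dimethoxychromone F8. Formate reduction (Pd(OAc)2, PPh3, HCO2Na, DMF, 80 °C) through oxidative addition of zerovalent palladium to the C3–Br bond and hydride transfer then gives 14.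

## Further compounds

F1 | step 6 | 3-(4-benzyloxy-3-methoxyphenyl)propan-1-ol | COc1cc(CCCO)ccc1OCc1ccccc1
F2 | step 6 | 3-(4-benzyloxy-3-methoxyphenyl)propanoic acid | COc1cc(CCC(=O)O)ccc1OCc1ccccc1
F3 | step 6 | 1-(2-hydroxy-4,5-dimethoxyphenyl)ethanone | COc1cc(O)c(C(C)=O)cc1OC
F4 | step 6 | 2-acetyl-4,5-dimethoxyphenyl 3-(4-benzyloxy-3-methoxyphenyl)propanoate | COc1cc(OC(=O)CCc2ccc(OCc3ccccc3)c(OC)c2)c(C(C)=O)cc1OC
F5 | step 6 | 5-(4-benzyloxy-3-methoxyphenyl)-1-(2-hydroxy-4,5-dimethoxyphenyl)pentane-1,3-dione | COc1cc(O)c(C(=O)CC(=O)CCc2ccc(OCc3ccccc3)c(OC)c2)cc1OC
F6 | step 3 | 5,6-dimethoxy-3-(trimethylsilyloxy)benzofuran | COc1cc2occ(O[Si](C)(C)C)c2cc1OC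
F7 | step 3 | 2-[2-(4-benzyloxy-3-methoxyphenyl)-1-(trimethylsilyloxy)ethyl]-5,6-dimethoxybenzofuran-3(2H)-one (mixture of racemic diastereomers) | COc1cc2OC(C(O[Si](C)(C)C)Cc3ccc(OCc4ccccc4)c(OC)c3)C(=O)c2cc1OC
F0 | step 4 | none | none
F8 | step 7 | 3-bromo-2-[2-(4-hydroxy-3-methoxyphenyl)ethyl]-6,7-dimethoxychromone | COc1cc(CCc2oc3cc(OC)c(OC)cc3c(=O)c2Br)ccc1O
A1 | alternative 1 | (Z)-3-(3,4-dimethoxyphenoxy)-5-[3-methoxy-4-(tosyloxy)phenyl]pent-2-enoic acid | COc1ccc(O/C(CCc2ccc(OS(=O)(=O)c3ccc(C)cc3)c(OC)c2)=C\C(=O)O)cc1OC
A2 | alternative 1 | 2-{2-[3-methoxy-4-(tosyloxy)phenyl]ethyl}-6,7-dimethoxychromone | COc1cc(CCc2cc(=O)c3cc(OC)c(OC)cc3o2)ccc1OS(=O)(=O)c1ccc(C)cc1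
A3 | alternative 2 | 5-(4-acetoxy-3-methoxyphenyl)-1-(3,4-dimethoxyphenyl)pentane-1,3-dione | COc1ccc(C(=O)CC(=O)CCc2ccc(OC(C)=O)c(OC)c2)cc1OC
A4 | alternative 2 | 2-[2-(4-acetoxy-3-methoxyphenyl)ethyl]-6,7-dimethoxychromone | COc1cc(CCc2cc(=O)c3cc(OC)c(OC)cc3o2)ccc1OC(C)=O
A5 | alternative 3 | 2-iodo-4,5-dimethoxyphenol | COc1cc(O)c(I)cc1OC
A6 | alternative 3 | carbon monoxide | [C-]#[O+]
A7 | alternative 3 | 4-(4-benzyloxy-3-methoxyphenyl)but-1-yne | C#CCCc1ccc(OCc2ccccc2)c(OC)c1
A8 | alternative 3 | 2-[2-(4-benzyloxy-3-methoxyphenyl)ethyl]-6,7-dimethoxychromone | COc1cc(CCc2cc(=O)c3cc(OC)c(OC)cc3o2)ccc1OCc1ccccc1
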